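## The problem

The target is a germacranolide: a ten-membered carbocycle (C1–C10) fused at C6–C7 to a butenolide. The tetrasubstituted C7=C11 double bond carries the C13 acetoxymethyl group, a C1 ketone is conjugated to the exocyclic C10=C14 methylene, and the ring bears a cis-4,5-epoxide and a methacrylate at C8. Four stereocentres must be set (4S, 5R, 6R, 8R). C4 and C5 are the two ends of one epoxide derived from a Z-olefin and can be set together by reagent control. C5 can then direct C6, because the 5,6-anti relation is the Felkin outcome of adding a carbon nucleophile to an α,β-epoxy aldehyde. C8 lies across the flat butenolide from C6 and cannot be induced reliably in an open chain, so it is best taken from the chiral pool. Several groups are fragile: the α-methylene ketone is a Michael acceptor and should appear last; the trisubstituted epoxide will not tolerate acid while a free hydroxyl at C1 or C8 sits within reach; the butenolide has acidic γ-hydrogens at C6 and C8; and the allylic C13 acetate can be ionised by low-valent metals. The feature that makes a gentle ring closure possible is the C8–C9–C10 segment: C8(O)–C9H2 is the imprint of an opened terminal oxirane and C10, an sp2 carbon bearing the C14 methylene, is the imprint of a 1,1-disubstituted alkenyl halide, so C9–C10 can be formed by joining two electrophiles.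

## Retrosynthesis

**Oxidation level and esters (29 back to 25).** No C–C bond is cut. The C1 ketone of 29 is traced to allylic alcohol 28, the C13 acetate to diol 27, 27 to bis-silyl ether 26, and the C8 methacrylate to alcohol 25. C1 is carried as a silyl-protected carbinol and not as a ketal, because its release needs only buffered fluoride and a neutral oxidation, whereas ketal hydrolysis would put acid next to the epoxide. The price is one spectator stereocentre at C1 and the need to distinguish the primary C13 hydroxyl from the secondary C1 hydroxyl in 27.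

**Ring closure (25 back to 23).** The C9–C10 bond is cut, which opens the carbocycle to the epoxide–alkenyl bromide 23. The neighbouring cuts are less attractive: C6–C7 would create C6 during ring closure, and C1–C10 or C1–C2 would need a carbonyl-level partner that must be masked twice. C9–C10 is the only ring bond whose two ends are simple, storable electrophiles and whose formation creates no stereocentre. Precursor 23 already holds all four stereocentres, the epoxide and the lactone. The forward reaction must open only the terminal oxirane at C9 (through iodohydrin 24) and join it to C10 faster than chains can couple with each other.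

**Terminal oxirane (23 back to 20).** The C9–O bond is cut: 23 comes from diol 21 through its primary tosylate 22, and 21 from the bis(triethylsilyl) ether 20. Silyl ethers are chosen over an acetonide for the C8/C9 diol because buffered fluoride frees the diol without exposing the C4–C5 epoxide and the nearby C8 hydroxyl to acid. The C8–O bond is never broken, so the chiral-pool configuration is kept.

**C1 unit (20 back to 13).** The C1–C10 bond is cut. The 2-bromoallyl silyl ether of 20 derives from aldehyde 13 and vinylmagnesium bromide 14 through allylic alcohol 15, enone 16, bromoenone 18 and carbinol 19. This is done after the butenolide is in place so that no alkenyl bromide is present during the chromium-mediated coupling. The sequence must tolerate the lactone and the epoxide and should fix C1 in a single configuration.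

**Masked aldehyde (13 back to 12).** The C1=C(CH3)2 bond is cut by ozonolysis. The isopropylidene end of the nerol chain in 12 serves as a latent C1 aldehyde and needs no protecting group. The reaction must spare the electron-poor, tetrasubstituted butenolide double bond.

**Butenolide (12 back to 7 and 10).** The C6–C7 bond and the lactone C12–O bond are cut, giving enol triflate 7 and epoxy aldehyde 10, joined through hydroxy ester 11. This one intermolecular step delivers the whole butenolide and sets C6 next to the controlling epoxide, at a stage where a minor C6 epimer can be removed. It asks for a Z enol triflate (triflate cis to the ester) and for Felkin addition.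

**Epoxy aldehyde (10 back to 8).** Aldehyde 10 comes from epoxy alcohol 9 by oxidation, and 9 from nerol 8 by asymmetric epoxidation. The Z geometry of 8 supplies the cis relation of C3 and C6 on the epoxide.

**Enol triflate (7 back to 1 and 3).** Triflate 7 comes from diol 6 by silylation, 6 from acetonide 5, 5 from β-keto ester 4, and 4 from a crossed Claisen cut (C7–C11) into silyl ether 2 and glycerate 3. Ester 2 is the silyl ether of 1. The acetonide is removed here, on a small molecule with no epoxide, where acid is harmless.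

## Roads not taken

Alternative 1: The cut is C6–C7 together with the lactone C–O bond, made in the ring-closing step. The open-chain enol triflate aldehyde A1 would be treated with CrCl2 and catalytic NiCl2; the alkenylchromium adds to the C6 aldehyde and the alkoxide closes the butenolide, giving macrocycle A2.
- Merits: the reaction class is a well-established macrocyclisation, ring and lactone form together, and A2 needs only desilylation and oxidation at C1.
- Weak points: C6 is created during closure of a ten-membered ring, where the conformation of the transition state, not the Felkin preference, decides the face. A1 must also carry an allylic acetate and a methacrylate through low-valent nickel and chromium, and its C8–C10 segment has to be built separately with its own stereocontrol.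
- Comparison: in precedent for the ring closure and in brevity after it, this road is better. The chosen plan sets against this that its ring closure creates no stereocentre, that C6 is set intermolecularly in step 8 where an epimer can be separated, and that no ester leaving group is present when nickel is used.

Alternative 2: The cut is C2–C3, reached by ring contraction. The twelve-membered allyl β-keto lactone A3 would be ionised by Pd(PPh3)4 at the allylic C3–O bond, lose CO2, and the C1–C2 enolate would attack C3 to give the ten-membered α-methylene ketone A4.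
- Merits: the C–C bond forms inside an ion pair born from an easily closed macrolactone, so no high-dilution C–C coupling is needed, and C1 appears directly as the ketone without a protecting group or spectator stereocentre.
- Weak points: the allyl terminus can be attacked at C5 instead of C3, and the Z geometry of C4=C5 can be lost by isomerisation of the allylpalladium. A4 still lacks the epoxide, has C6 in the wrong configuration and both lactone carbons at the alcohol level, so a long endgame follows: face- and site-selective epoxidation beside two other alkenes, inversion at C6, oxidation and lactonisation, and protecting-group exchange.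
- Comparison: this road is better in the ease of ring formation and in the handling of C1. The chosen plan sets against this that every stereocentre, the epoxide and the lactone are in place before the ring closes and that only four steps follow.

Alternative 3: The cut is C10–C1 and C1–C2, with C1 delivered as carbon monoxide. The vinyl group of bromide A5 would be hydroborated with 9-BBN, and Pd(PPh3)4 with K3PO4 under CO would join the C10 alkenyl bromide and the C2 borane through an acylpalladium to give enone A6.
- Merits: two ring bonds form at once, the enone arrives unmasked, and the five steps the chosen route spends on C1 (vinyl addition, oxidation, bromination, reduction, silylation) plus the final oxidation are saved.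
- Weak points: direct coupling without CO insertion would give a nine-membered ring, and a carbonylative alkyl coupling that closes a ten-membered ring has no close model. Hydroboration must select the vinyl group in the presence of the alkenyl bromide. The reactive α-methylene ketone is then exposed to base and palladium, and must survive acetonide cleavage, epoxide formation and removal of two p-methoxybenzyl ethers.
- Comparison: this road is better in step economy at C1. The chosen plan sets against this a single bond-forming event whose intermolecular version is known, an epoxide that is already present, and an enone that is released in the last step.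

Key step: step 17

## Route

Assumption: the C1 carbinol configuration of 19–28 is a spectator that step 21 erases; the 1R series (from the (S)-oxazaborolidine) is drawn, and the 1S series would serve equally.

Remark on names: germacrane numbering is used in the text (C1–C10 ring carbons, C11–C13 lactone carbons with C12 the carbonyl, C14 the methylene on C10). TES = triethylsilyl, TBS = tert-butyldimethylsilyl, TBDPS = tert-butyldiphenylsilyl, Ts = p-toluenesulfonyl.

Step 1
Reactants: 1 methyl 3-hydroxypropanoate
Product: 2 methyl 3-[(tert-butyldiphenylsilyl)oxy]propanoate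
Conditions: t-BuPh2SiCl, imidazole, DMF, 0 °C to rt
Reagents that add atoms: tert-butyl(chloro)diphenylsilane, CC(C)(C)[Si](Cl)(c1ccccc1)c1ccccc1
Why: Silylation of a primary alcohol. The TBDPS ether survives the acidic acetonide cleavage of step 4 and is a poor leaving group for the β-oxygenated ester enolate of step 2.

Step 2
Reactants: 2 methyl 3-[(tert-butyldiphenylsilyl)oxy]propanoate; 3 methyl (4R)-2,2-dimethyl-1,3-dioxolane-4-carboxylate
Product: 4 methyl 2-{[(tert-butyldiphenylsilyl)oxy]methyl}-3-[(4R)-2,2-dimethyl-1,3-dioxolan-4-yl]-3-oxopropanoate (C2 epimers)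
Conditions: 2 (2 equiv), LiN(iPr)2 (2 equiv), THF, −78 °C; then 3 (1 equiv), −78 to −45 °C; AcOH quench
Reagents that add atoms: none
Why: Crossed Claisen condensation: the lithium enolate of 2 acylates the activated α-alkoxy ester 3, and the second equivalent of enolate deprotonates the product between its two carbonyls. That enolate protects the C8 hydrogen from epimerisation, and the low temperature suppresses β-elimination of silanolate.

Step 3
Reactants: 4 β-keto ester
Product: 5 methyl (2Z)-2-{[(tert-butyldiphenylsilyl)oxy]methyl}-3-[(4R)-2,2-dimethyl-1,3-dioxolan-4-yl]-3-{[(trifluoromethyl)sulfonyl]oxy}prop-2-enoate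
Conditions: NaH, Et2O, 0 °C; (CF3SO2)2O, −78 to 0 °C
Reagents that add atoms: trifluoromethanesulfonic anhydride, O=S(=O)(OS(=O)(=O)C(F)(F)F)C(F)(F)F
Why: O-Sulfonylation of a β-keto ester enolate. The sodium enolate is chelated by the ester carbonyl in the non-coordinating solvent, so the triflate should end up cis to the ester (Z), the geometry needed for lactonisation in step 8.

Step 4
Reactants: 5 enol triflate acetonide
Product: 6 methyl (2Z,4R)-2-{[(tert-butyldiphenylsilyl)oxy]methyl}-4,5-dihydroxy-3-{[(trifluoromethyl)sulfonyl]oxy}pent-2-enoate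
Conditions: CF3CO2H/H2O (4:1), CH2Cl2, 0 °C
Reagents that add atoms: none
Why: Acid hydrolysis of a terminal isopropylidene acetal on a substrate with no epoxide; the enol triflate and the TBDPS ether are acid-stable. The C8 hydroxyl is trans to the ester across the double bond and cannot lactonise.

Step 5
Reactants: 6 diol
Product: 7 methyl (2Z,4R)-2-{[(tert-butyldiphenylsilyl)oxy]methyl}-4,5-bis[(triethylsilyl)oxy]-3-{[(trifluoromethyl)sulfonyl]oxy}pent-2-enoate
Conditions: Et3SiOSO2CF3, 2,6-lutidine, CH2Cl2, −78 °C
Reagents that add atoms: triethylsilyl trifluoromethanesulfonate, CC[Si](CC)(CC)OS(=O)(=O)C(F)(F)F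
Why: Silylation with a silyl triflate and a non-nucleophilic base, which cannot attack the electrophilic enol triflate. The TES ethers are the only groups in the later intermediates that buffered HF removes quickly.

Step 6
Reactants: 8 nerol
Product: 9 [(2R,3S)-3-methyl-3-(4-methylpent-3-en-1-yl)oxiran-2-yl]methanol
Conditions: Ti(OiPr)4 (cat.), D-(−)-diethyl tartrate, t-BuOOH, 4 Å molecular sieves, CH2Cl2, −20 °C
Reagents that add atoms: tert-butyl hydroperoxide, CC(C)(C)OO
Why: Sharpless asymmetric epoxidation; only the allylic alcohol double bond reacts. The D-(−)-tartrate should deliver oxygen to the face that gives the (2R,3S) epoxide, which becomes 4S,5R, and the Z olefin fixes the cis relation of C3 and C6.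

Step 7
Reactants: 9 epoxy alcohol
Product: 10 (2S,3S)-3-methyl-3-(4-methylpent-3-en-1-yl)oxirane-2-carbaldehyde
Conditions: Dess–Martin periodinane, NaHCO3, CH2Cl2, 0 °C
Reagents that add atoms: none
Why: Dess–Martin oxidation of a primary alcohol under buffered conditions that leave the epoxide intact. The oxiranyl α-hydrogen does not enolise, so the stereocentres are secure (the descriptor at C2 changes only through priority).

Step 8
Reactants: 7 enol triflate; 10 epoxy aldehyde
Product: 12 (5R)-5-[(2R,3S)-3-methyl-3-(4-methylpent-3-en-1-yl)oxiran-2-yl]-4-[(1S)-1,2-bis(triethylsilyloxy)ethyl]-3-{[(tert-butyldiphenylsilyl)oxy]methyl}furan-2(5H)-one, via hydroxy ester 11 (not isolated)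
Conditions: CrCl2 (6 equiv), NiCl2 (2 mol%), DMF, rt; aqueous sodium serinate work-up
Reagents that add atoms: none
Why: Nozaki–Hiyama–Kishi coupling: zerovalent nickel inserts into the C7–O triflate bond, transmetalation gives the alkenylchromium, which adds only to the aldehyde, and the chromium alkoxide of 11 closes onto the cis methyl ester. C6 is set by the C5 epoxide: attack anti to the epoxide C–O bond (Felkin–Anh/Cornforth) should give the 5,6-anti, 6R adduct.

Step 9
Reactants: 12 butenolide
Product: 13 (5R)-5-[(2R,3S)-3-methyl-3-(3-oxopropyl)oxiran-2-yl]-4-[(1S)-1,2-bis(triethylsilyloxy)ethyl]-3-{[(tert-butyldiphenylsilyl)oxy]methyl}furan-2(5H)-one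
Conditions: O3, CH2Cl2, −78 °C (Sudan Red 7B end point); PPh3, −78 °C to rt
Reagents that add atoms: ozone, [O-][O+]=O
Why: Ozonolysis with reductive work-up. The electron-rich trisubstituted olefin is consumed long before the tetrasubstituted, electron-poor butenolide double bond.

Step 10
Reactants: 13 aldehyde; 14 vinylmagnesium bromide
Product: 15 (5R)-5-[(2R,3S)-3-(3-hydroxypent-4-en-1-yl)-3-methyloxiran-2-yl]-4-[(1S)-1,2-bis(triethylsilyloxy)ethyl]-3-{[(tert-butyldiphenylsilyl)oxy]methyl}furan-2(5H)-one (C1 epimers)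
Conditions: THF, −78 °C; aqueous NH4Cl at −78 °C
Reagents that add atoms: none
Why: Grignard 1,2-addition; at −78 °C the aldehyde is far more electrophilic than the hindered lactone. C1 forms without control and is flattened in step 11, and the cold quench keeps the magnesium alkoxide from attacking the epoxide.

Step 11
Reactants: 15 allylic alcohol
Product: 16 (5R)-5-[(2R,3S)-3-methyl-3-(3-oxopent-4-en-1-yl)oxiran-2-yl]-4-[(1S)-1,2-bis(triethylsilyloxy)ethyl]-3-{[(tert-butyldiphenylsilyl)oxy]methyl}furan-2(5H)-one
Conditions: Dess–Martin periodinane, NaHCO3, CH2Cl2, 0 °C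
Reagents that add atoms: none
Why: Dess–Martin oxidation of a secondary allylic alcohol to the vinyl ketone. The buffer keeps the γ,δ-epoxy alcohol from cyclising before it is oxidised.

Step 12
Reactants: 16 vinyl ketone
Product: 18 (5R)-5-[(2R,3S)-3-(4-bromo-3-oxopent-4-en-1-yl)-3-methyloxiran-2-yl]-4-[(1S)-1,2-bis(triethylsilyloxy)ethyl]-3-{[(tert-butyldiphenylsilyl)oxy]methyl}furan-2(5H)-one, via dibromide 17 (not isolated)
Conditions: Br2, CH2Cl2, −78 °C; then Et3N, −78 to 0 °C
Reagents that add atoms: bromine, BrBr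
Why: Bromination–dehydrobromination of an enone. Br2 adds to the only reactive alkene, and Et3N removes the acidic C10 hydrogen of 17 with loss of the C14 bromide (E1cB); no acid is formed while the epoxide is present.

Step 13
Reactants: 18 α-bromo enone
Product: 19 (5R)-5-[(2R,3S)-3-[(3R)-4-bromo-3-hydroxypent-4-en-1-yl]-3-methyloxiran-2-yl]-4-[(1S)-1,2-bis(triethylsilyloxy)ethyl]-3-{[(tert-butyldiphenylsilyl)oxy]methyl}furan-2(5H)-one
Conditions: (S)-2-methyl-CBS-oxazaborolidine (0.3 equiv), catecholborane, toluene, −78 °C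
Reagents that add atoms: none
Why: Corey–Bakshi–Shibata reduction. The α-bromovinyl group acts as the large substituent, so the (S)-catalyst should give the 1R carbinol under catalyst control, remote from the other stereocentres; the lactone is not reduced at −78 °C.

Step 14
Reactants: 19 bromoallylic alcohol
Product: 20 (5R)-5-[(2R,3S)-3-{(3R)-4-bromo-3-[(tert-butyldimethylsilyl)oxy]pent-4-en-1-yl}-3-methyloxiran-2-yl]-4-[(1S)-1,2-bis(triethylsilyloxy)ethyl]-3-{[(tert-butyldiphenylsilyl)oxy]methyl}furan-2(5H)-one
Conditions: t-BuMe2SiCl, imidazole, DMAP (cat.), DMF, rt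
Reagents that add atoms: tert-butyl(chloro)dimethylsilane, CC(C)(C)[Si](C)(C)Cl
Why: Silylation under basic conditions, chosen over a Lewis-acidic silyl triflate because the free C1 hydroxyl sits four atoms from the tertiary epoxide carbon C4.

Step 15
Reactants: 20 tetrasilyl ether
Product: 21 (5R)-5-[(2R,3S)-3-{(3R)-4-bromo-3-[(tert-butyldimethylsilyl)oxy]pent-4-en-1-yl}-3-methyloxiran-2-yl]-4-[(1S)-1,2-dihydroxyethyl]-3-{[(tert-butyldiphenylsilyl)oxy]methyl}furan-2(5H)-one
Conditions: HF·pyridine, excess pyridine, THF, 0 °C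
Reagents that add atoms: none
Why: Selective desilylation: the TES ethers are cleaved much faster than the secondary TBS and primary TBDPS ethers. The pyridine buffer and low temperature keep the C4–C5 epoxide closed beside the freed C8 hydroxyl.

Step 16
Reactants: 21 diol
Product: 23 (5R)-5-[(2R,3S)-3-{(3R)-4-bromo-3-[(tert-butyldimethylsilyl)oxy]pent-4-en-1-yl}-3-methyloxiran-2-yl]-4-[(2S)-oxiran-2-yl]-3-{[(tert-butyldiphenylsilyl)oxy]methyl}furan-2(5H)-one, via primary tosylate 22 (not isolated)
Conditions: TsCl, Et3N, Bu2SnO (cat.), CH2Cl2, 0 °C to rt; then K2CO3, MeOH, 0 °C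
Reagents that add atoms: p-toluenesulfonyl chloride, Cc1ccc(cc1)S(Cl)(=O)=O (its atoms stay only in 22)
Why: Tin-catalysed selective sulfonylation of the primary hydroxyl, then 3-exo-tet closure by the C8 alkoxide. The C8–O bond is not broken, so C8 keeps the chiral-pool configuration, and the fast closure at 0 °C should outrun γ-deprotonation of the butenolide.

Step 17
Reactants: 23 epoxide–alkenyl bromide
Product: 25 (1R,4S,5R,6R,8R)-1-[(tert-butyldimethylsilyl)oxy]-13-[(tert-butyldiphenylsilyl)oxy]-4,5-epoxy-8-hydroxygermacra-7(11),10(14)-dien-12,6-olide, via iodohydrin 24 (not isolated)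
Conditions: NiBr2(dme) (30 mol%), 2,2'-bipyridine (36 mol%), NaI (50 mol%), Et3N·HCl (1.5 equiv), Mn powder (4 equiv), DMPU, 25 °C; 23 added by syringe pump to a final 0.004 M
Reagents that add atoms: sodium iodide, [Na+].[I-] (iodine only in 24)
Why: Proposed new method: iodide, with Et3N·HCl as proton donor, opens the monosubstituted oxirane of 23 at its CH2 terminus (C9) to give iodohydrin 24; zerovalent nickel–bipyridine abstracts the iodine to leave a C9 radical, which is captured by the divalent alkenylnickel bromide formed by oxidative addition at C10, and reductive elimination from trivalent nickel forms C9–C10 while manganese returns nickel to the zerovalent state. The closest known reaction type is the intermolecular nickel-catalysed reductive cross-electrophile coupling of aryl and alkenyl halides with epoxides under iodide co-catalysis; its use to close a ring is new. The ten-membered carbocycle closes when the tethered radical meets nickel and the resulting nickelacycle contracts by reductive elimination, so this is a macrocyclisation by C(sp3)–C(sp2) bond formation in which both reactive ends exist only at catalytic, low stationary concentration while 23 is fed slowly at high dilution. No stereocentre is created: C8 keeps its configuration because its C–O bond is never broken, and C1, C4, C5 and C6 are spectators. The step needs iodide to attack only C9, which the unhindered terminus secures against the trisubstituted C4–C5 oxirane and against the allylic C8 carbon shielded by the fully substituted butenolide. It also needs oxidative addition at the alkenyl bromide to outrun ionisation of the allylic oxirane, which the electron-poor C7=C11 double bond disfavours, and capture of the C9 radical at nickel to outrun its attack on the butenolide.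

Step 18
Reactants: 25 macrocyclic alcohol
Product: 26 (1R,4S,5R,6R,8R)-1-[(tert-butyldimethylsilyl)oxy]-13-[(tert-butyldiphenylsilyl)oxy]-4,5-epoxy-8-(methacryloyloxy)germacra-7(11),10(14)-dien-12,6-olide
Conditions: methacrylic anhydride, Et3N, DMAP (cat.), CH2Cl2, 0 °C to rt
Reagents that add atoms: methacrylic anhydride, CC(=C)C(=O)OC(=O)C(C)=C
Why: DMAP-catalysed acylation of the only free hydroxyl. Capping C8–OH also removes the nucleophile that could open the C4–C5 epoxide across the ring.

Step 19
Reactants: 26 bis-silyl ether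
Product: 27 (1R,4S,5R,6R,8R)-4,5-epoxy-1,13-dihydroxy-8-(methacryloyloxy)germacra-7(11),10(14)-dien-12,6-olide
Conditions: Bu4NF, AcOH (1:1), THF, 0 °C to rt
Reagents that add atoms: none
Why: Fluoride desilylation of both silyl ethers. The acetic acid buffer keeps the medium near neutral, so the epoxide is not activated towards the freed C1 hydroxyl and the methacrylate does not migrate from O8 to O13.

Step 20
Reactants: 27 diol
Product: 28 (1R,4S,5R,6R,8R)-13-acetoxy-4,5-epoxy-1-hydroxy-8-(methacryloyloxy)germacra-7(11),10(14)-dien-12,6-olide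
Conditions: AcCl (1.1 equiv), 2,4,6-collidine, CH2Cl2, −78 °C
Reagents that add atoms: acetyl chloride, CC(Cl)=O
Why: Chemoselective acetylation of a primary alcohol with acetyl chloride and a hindered pyridine at low temperature. The secondary C1 hydroxyl, flanked by the ring and the C10 methylene, should react much more slowly.

Step 21
Reactants: 28 allylic alcohol
Product: 29 (4S,5R,6R,8R)-13-acetoxy-4,5-epoxy-8-(methacryloyloxy)-1-oxogermacra-7(11),10(14)-dien-12,6-olide (CNP0266914.1)
Conditions: Dess–Martin periodinane, NaHCO3, CH2Cl2, 0 °C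
Reagents that add atoms: none
Why: Dess–Martin oxidation of the secondary allylic alcohol under buffered, neutral conditions. The reactive α-methylene ketone is released last, and the spectator stereocentre at C1 disappears.

## Compound list

1 | methyl 3-hydroxypropanoate | COC(=O)CCO | starting material
2 | methyl 3-[(tert-butyldiphenylsilyl)oxy]propanoate | COC(=O)CCO[Si](c1ccccc1)(c1ccccc1)C(C)(C)C | intermediate
3 | methyl (4R)-2,2-dimethyl-1,3-dioxolane-4-carboxylate | COC(=O)[C@H]1COC(C)(C)O1 | starting material
4 | methyl 2-{[(tert-butyldiphenylsilyl)oxy]methyl}-3-[(4R)-2,2-dimethyl-1,3-dioxolan-4-yl]-3-oxopropanoate (C2 epimers) | COC(=O)C(CO[Si](c1ccccc1)(c1ccccc1)C(C)(C)C)C(=O)[C@H]1COC(C)(C)O1 | intermediate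
5 | methyl (2Z)-2-{[(tert-butyldiphenylsilyl)oxy]methyl}-3-[(4R)-2,2-dimethyl-1,3-dioxolan-4-yl]-3-{[(trifluoromethyl)sulfonyl]oxy}prop-2-enoate | COC(=O)/C(CO[Si](c1ccccc1)(c1ccccc1)C(C)(C)C)=C(\OS(=O)(=O)C(F)(F)F)[C@H]1COC(C)(C)O1 | intermediate
6 | methyl (2Z,4R)-2-{[(tert-butyldiphenylsilyl)oxy]methyl}-4,5-dihydroxy-3-{[(trifluoromethyl)sulfonyl]oxy}pent-2-enoate | COC(=O)/C(CO[Si](c1ccccc1)(c1ccccc1)C(C)(C)C)=C(\OS(=O)(=O)C(F)(F)F)[C@H](O)CO | intermediate
7 | methyl (2Z,4R)-2-{[(tert-butyldiphenylsilyl)oxy]methyl}-4,5-bis[(triethylsilyl)oxy]-3-{[(trifluoromethyl)sulfonyl]oxy}pent-2-enoate | COC(=O)/C(CO[Si](c1ccccc1)(c1ccccc1)C(C)(C)C)=C(\OS(=O)(=O)C(F)(F)F)[C@H](O[Si](CC)(CC)CC)CO[Si](CC)(CC)CC | intermediate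
8 | nerol, (2Z)-3,7-dimethylocta-2,6-dien-1-ol | CC(C)=CCC/C(C)=C\CO | starting material
9 | [(2R,3S)-3-methyl-3-(4-methylpent-3-en-1-yl)oxiran-2-yl]methanol | CC(C)=CCC[C@]1(C)O[C@@H]1CO | intermediate
10 | (2S,3S)-3-methyl-3-(4-methylpent-3-en-1-yl)oxirane-2-carbaldehyde | CC(C)=CCC[C@]1(C)O[C@@H]1C=O | intermediate
11 | methyl (2E,4R)-2-{[(tert-butyldiphenylsilyl)oxy]methyl}-3-[(1S)-1,2-bis(triethylsilyloxy)ethyl]-4-hydroxy-4-[(2R,3S)-3-methyl-3-(4-methylpent-3-en-1-yl)oxiran-2-yl]but-2-enoate (hydroxyl-bearing carbon cis to the ester) | CC(C)=CCC[C@]1(C)O[C@@H]1[C@H](O)/C(=C(/CO[Si](c1ccccc1)(c1ccccc1)C(C)(C)C)C(=O)OC)[C@H](O[Si](CC)(CC)CC)CO[Si](CC)(CC)CC | intermediate (not isolated)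
12 | (5R)-5-[(2R,3S)-3-methyl-3-(4-methylpent-3-en-1-yl)oxiran-2-yl]-4-[(1S)-1,2-bis(triethylsilyloxy)ethyl]-3-{[(tert-butyldiphenylsilyl)oxy]methyl}furan-2(5H)-one | CC(C)=CCC[C@]1(C)O[C@@H]1[C@@H]1OC(=O)C(CO[Si](c2ccccc2)(c2ccccc2)C(C)(C)C)=C1[C@H](O[Si](CC)(CC)CC)CO[Si](CC)(CC)CC | intermediate
13 | (5R)-5-[(2R,3S)-3-methyl-3-(3-oxopropyl)oxiran-2-yl]-4-[(1S)-1,2-bis(triethylsilyloxy)ethyl]-3-{[(tert-butyldiphenylsilyl)oxy]methyl}furan-2(5H)-one | O=CCC[C@]1(C)O[C@@H]1[C@@H]1OC(=O)C(CO[Si](c2ccccc2)(c2ccccc2)C(C)(C)C)=C1[C@H](O[Si](CC)(CC)CC)CO[Si](CC)(CC)CC | intermediate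
14 | vinylmagnesium bromide | C=C[Mg]Br | starting material
15 | (5R)-5-[(2R,3S)-3-(3-hydroxypent-4-en-1-yl)-3-methyloxiran-2-yl]-4-[(1S)-1,2-bis(triethylsilyloxy)ethyl]-3-{[(tert-butyldiphenylsilyl)oxy]methyl}furan-2(5H)-one (both carbinol epimers) | C=CC(O)CC[C@]1(C)O[C@@H]1[C@@H]1OC(=O)C(CO[Si](c2ccccc2)(c2ccccc2)C(C)(C)C)=C1[C@H](O[Si](CC)(CC)CC)CO[Si](CC)(CC)CC | intermediate
16 | (5R)-5-[(2R,3S)-3-methyl-3-(3-oxopent-4-en-1-yl)oxiran-2-yl]-4-[(1S)-1,2-bis(triethylsilyloxy)ethyl]-3-{[(tert-butyldiphenylsilyl)oxy]methyl}furan-2(5H)-one | C=CC(=O)CC[C@]1(C)O[C@@H]1[C@@H]1OC(=O)C(CO[Si](c2ccccc2)(c2ccccc2)C(C)(C)C)=C1[C@H](O[Si](CC)(CC)CC)CO[Si](CC)(CC)CC | intermediate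
17 | (5R)-5-[(2R,3S)-3-(4,5-dibromo-3-oxopentyl)-3-methyloxiran-2-yl]-4-[(1S)-1,2-bis(triethylsilyloxy)ethyl]-3-{[(tert-butyldiphenylsilyl)oxy]methyl}furan-2(5H)-one (both CHBr epimers) | BrCC(Br)C(=O)CC[C@]1(C)O[C@@H]1[C@@H]1OC(=O)C(CO[Si](c2ccccc2)(c2ccccc2)C(C)(C)C)=C1[C@H](O[Si](CC)(CC)CC)CO[Si](CC)(CC)CC | intermediate (not isolated)
18 | (5R)-5-[(2R,3S)-3-(4-bromo-3-oxopent-4-en-1-yl)-3-methyloxiran-2-yl]-4-[(1S)-1,2-bis(triethylsilyloxy)ethyl]-3-{[(tert-butyldiphenylsilyl)oxy]methyl}furan-2(5H)-one | C=C(Br)C(=O)CC[C@]1(C)O[C@@H]1[C@@H]1OC(=O)C(CO[Si](c2ccccc2)(c2ccccc2)C(C)(C)C)=C1[C@H](O[Si](CC)(CC)CC)CO[Si](CC)(CC)CC | intermediate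
19 | (5R)-5-[(2R,3S)-3-[(3R)-4-bromo-3-hydroxypent-4-en-1-yl]-3-methyloxiran-2-yl]-4-[(1S)-1,2-bis(triethylsilyloxy)ethyl]-3-{[(tert-butyldiphenylsilyl)oxy]methyl}furan-2(5H)-one | C=C(Br)[C@H](O)CC[C@]1(C)O[C@@H]1[C@@H]1OC(=O)C(CO[Si](c2ccccc2)(c2ccccc2)C(C)(C)C)=C1[C@H](O[Si](CC)(CC)CC)CO[Si](CC)(CC)CC | intermediate
20 | (5R)-5-[(2R,3S)-3-{(3R)-4-bromo-3-[(tert-butyldimethylsilyl)oxy]pent-4-en-1-yl}-3-methyloxiran-2-yl]-4-[(1S)-1,2-bis(triethylsilyloxy)ethyl]-3-{[(tert-butyldiphenylsilyl)oxy]methyl}furan-2(5H)-one | C=C(Br)[C@H](O[Si](C)(C)C(C)(C)C)CC[C@]1(C)O[C@@H]1[C@@H]1OC(=O)C(CO[Si](c2ccccc2)(c2ccccc2)C(C)(C)C)=C1[C@H](O[Si](CC)(CC)CC)CO[Si](CC)(CC)CC | intermediate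
21 | (5R)-5-[(2R,3S)-3-{(3R)-4-bromo-3-[(tert-butyldimethylsilyl)oxy]pent-4-en-1-yl}-3-methyloxiran-2-yl]-4-[(1S)-1,2-dihydroxyethyl]-3-{[(tert-butyldiphenylsilyl)oxy]methyl}furan-2(5H)-one | C=C(Br)[C@H](O[Si](C)(C)C(C)(C)C)CC[C@]1(C)O[C@@H]1[C@@H]1OC(=O)C(CO[Si](c2ccccc2)(c2ccccc2)C(C)(C)C)=C1[C@H](O)CO | intermediate
22 | (5R)-5-[(2R,3S)-3-{(3R)-4-bromo-3-[(tert-butyldimethylsilyl)oxy]pent-4-en-1-yl}-3-methyloxiran-2-yl]-4-[(1S)-1-hydroxy-2-(tosyloxy)ethyl]-3-{[(tert-butyldiphenylsilyl)oxy]methyl}furan-2(5H)-one | C=C(Br)[C@H](O[Si](C)(C)C(C)(C)C)CC[C@]1(C)O[C@@H]1[C@@H]1OC(=O)C(CO[Si](c2ccccc2)(c2ccccc2)C(C)(C)C)=C1[C@H](O)COS(=O)(=O)c1ccc(C)cc1 | intermediate (not isolated)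
23 | (5R)-5-[(2R,3S)-3-{(3R)-4-bromo-3-[(tert-butyldimethylsilyl)oxy]pent-4-en-1-yl}-3-methyloxiran-2-yl]-4-[(2S)-oxiran-2-yl]-3-{[(tert-butyldiphenylsilyl)oxy]methyl}furan-2(5H)-one | C=C(Br)[C@H](O[Si](C)(C)C(C)(C)C)CC[C@]1(C)O[C@@H]1[C@@H]1OC(=O)C(CO[Si](c2ccccc2)(c2ccccc2)C(C)(C)C)=C1[C@H]1CO1 | intermediate
24 | (5R)-5-[(2R,3S)-3-{(3R)-4-bromo-3-[(tert-butyldimethylsilyl)oxy]pent-4-en-1-yl}-3-methyloxiran-2-yl]-4-[(1S)-1-hydroxy-2-iodoethyl]-3-{[(tert-butyldiphenylsilyl)oxy]methyl}furan-2(5H)-one | C=C(Br)[C@H](O[Si](C)(C)C(C)(C)C)CC[C@]1(C)O[C@@H]1[C@@H]1OC(=O)C(CO[Si](c2ccccc2)(c2ccccc2)C(C)(C)C)=C1[C@H](O)CI | intermediate (not isolated)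
25 | (1R,4S,5R,6R,8R)-1-[(tert-butyldimethylsilyl)oxy]-13-[(tert-butyldiphenylsilyl)oxy]-4,5-epoxy-8-hydroxygermacra-7(11),10(14)-dien-12,6-olide | O[C@@H]1CC(=C)[C@H](O[Si](C)(C)C(C)(C)C)CC[C@]2(C)O[C@@H]2[C@@H]2OC(=O)C(CO[Si](c3ccccc3)(c3ccccc3)C(C)(C)C)=C21 | intermediate
26 | (1R,4S,5R,6R,8R)-1-[(tert-butyldimethylsilyl)oxy]-13-[(tert-butyldiphenylsilyl)oxy]-4,5-epoxy-8-(methacryloyloxy)germacra-7(11),10(14)-dien-12,6-olide | C=C(C)C(=O)O[C@@H]1CC(=C)[C@H](O[Si](C)(C)C(C)(C)C)CC[C@]2(C)O[C@@H]2[C@@H]2OC(=O)C(CO[Si](c3ccccc3)(c3ccccc3)C(C)(C)C)=C21 | intermediate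
27 | (1R,4S,5R,6R,8R)-4,5-epoxy-1,13-dihydroxy-8-(methacryloyloxy)germacra-7(11),10(14)-dien-12,6-olide | C=C(C)C(=O)O[C@@H]1CC(=C)[C@H](O)CC[C@]2(C)O[C@@H]2[C@@H]2OC(=O)C(CO)=C21 | intermediate
28 | (1R,4S,5R,6R,8R)-13-acetoxy-4,5-epoxy-1-hydroxy-8-(methacryloyloxy)germacra-7(11),10(14)-dien-12,6-olide | C=C(C)C(=O)O[C@@H]1CC(=C)[C@H](O)CC[C@]2(C)O[C@@H]2[C@@H]2OC(=O)C(COC(C)=O)=C21 | intermediate
29 | (4S,5R,6R,8R)-13-acetoxy-4,5-epoxy-8-(methacryloyloxy)-1-oxogermacra-7(11),10(14)-dien-12,6-olide (CNP0266914.1) | C=C(C)C(=O)O[C@@H]1CC(=C)C(=O)CC[C@]2(C)O[C@@H]2[C@@H]2OC(=O)C(COC(C)=O)=C21 | target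

## Step count and least certain steps

Total step count: 21. Longest linear sequence: 19 steps (steps 1–5 and 8–21, from 1); the nerol branch is 16 steps (6, 7, 8–21).

**Step 17 (key step, proposed new method).**
- What may go wrong: intermolecular radical capture leading to oligomers instead of ring closure; protonolysis of the alkenylnickel by the ammonium salt; 3-exo attack of the C9 radical on the butenolide followed by a 1,2-shift of the lactone ring; slow iodide opening of the C4–C5 oxirane.
- Fallback (known chemistry, sets out from 12): the ring is closed at C1–C10 by a Nozaki–Hiyama–Kishi macrocyclisation, and C9–C10 is bought as part of a 2-bromoallyl unit. Buffered HF·pyridine frees the C8,C9-diol F1, and NaIO4 cleaves it to the C8 aldehyde F2. The B-(2-bromoallyl)-1,3,2-diazaborolidine derived from N,N'-ditosyl-1,2-diphenylethane-1,2-diamine (the enantiomer that delivers 8R) adds C9, C10 and C14 to give the bromoallyl carbinol F3. Methacrylic anhydride/DMAP gives the C8 methacrylate F4. Ozonolysis of the trisubstituted olefin gives the C1 aldehyde F5. CrCl2 with catalytic NiCl2 in DMSO/THF at high dilution closes the ring to the macrocyclic C1 alcohol F6 (both C1 epimers). Bu4NF/AcOH gives the diol F7 (C1 epimers, the 1R member being 27), AcCl/collidine the C13 acetate F8 (C1 epimers, the 1R member being 28), and the oxidation of step 21 converts both epimers into 29, where the fallback rejoins the route.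

**Step 8.**
- What may go wrong: poor facial selectivity at the epoxy aldehyde, and slow coupling of the hindered, fully substituted alkenylchromium.
- Fallback (sets out from 10 and 7, returns at 12): C6 is set by reduction instead of addition. NaClO2/NaH2PO4/2-methyl-2-butene oxidises 10 to the epoxy acid F9, and PhSH with dicyclohexylcarbodiimide gives the S-phenyl thioester F10. Triflate 7 is converted with (Me3Sn)2, Pd(PPh3)4 and LiCl into the (Z)-alkenylstannane F11. A Liebeskind–Srogl coupling (Pd2(dba)3, tri(2-furyl)phosphine, copper thiophene-2-carboxylate CuO2CC4H3S) joins F10 and F11 to the C6 ketone F12. Zn(BH4)2 in Et2O, chelated between the ketone and the epoxide oxygen, should reduce F12 to the anti (6R) carbinol 11, which lactonises to 12.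

**Step 2.**
- What may go wrong: β-elimination of silanolate from the ester enolate before it is acylated, and epimerisation at C8 if the product enolate is not formed cleanly.
- Fallback (sets out from 3, returns at 4): 3 is converted with MeNHOMe·HCl and i-PrMgCl into the Weinreb amide F13, which is acylated by one equivalent of the lithium enolate of 2 at −78 °C. The stable tetrahedral intermediate releases 4 only on acidic quench.

**Step 16.**
- What may go wrong: competing attack of the C8 alkoxide on the C4–C5 epoxide, or γ-deprotonation of the butenolide (epimerisation at C6 or C8) under the basic closure.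
- Fallback (sets out from 21, returns at 23): Mitsunobu cyclodehydration with PPh3 and diisopropyl azodicarboxylate in toluene activates the primary hydroxyl and closes the oxirane from the C8 oxygen under neutral conditions, with retention at C8; no new compound is formed.

**Step 20.**
- What may go wrong: acetylation of the C1 hydroxyl as well, or acyl migration between O8 and O13.
- Fallback (sets out from 27, returns at 29): the order is reversed. MnO2 in CH2Cl2 oxidises the secondary allylic C1 alcohol, while the C13 hydroxymethyl group on the electron-poor butenolide double bond should react slowly, giving the keto alcohol F14. Ac2O/pyridine then acetylates the only remaining hydroxyl to give 29.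

## Further compounds

F1 | step 17 | (5R)-5-[(2R,3S)-3-methyl-3-(4-methylpent-3-en-1-yl)oxiran-2-yl]-4-[(1S)-1,2-dihydroxyethyl]-3-{[(tert-butyldiphenylsilyl)oxy]methyl}furan-2(5H)-one | CC(C)=CCC[C@]1(C)O[C@@H]1[C@@H]1OC(=O)C(CO[Si](c2ccccc2)(c2ccccc2)C(C)(C)C)=C1[C@H](O)CO
F2 | step 17 | (2R)-2-[(2R,3S)-3-methyl-3-(4-methylpent-3-en-1-yl)oxiran-2-yl]-4-{[(tert-butyldiphenylsilyl)oxy]methyl}-5-oxo-2,5-dihydrofuran-3-carbaldehyde | CC(C)=CCC[C@]1(C)O[C@@H]1[C@@H]1OC(=O)C(CO[Si](c2ccccc2)(c2ccccc2)C(C)(C)C)=C1C=O
F3 | step 17 | (5R)-5-[(2R,3S)-3-methyl-3-(4-methylpent-3-en-1-yl)oxiran-2-yl]-4-[(1R)-3-bromo-1-hydroxybut-3-en-1-yl]-3-{[(tert-butyldiphenylsilyl)oxy]methyl}furan-2(5H)-one | CC(C)=CCC[C@]1(C)O[C@@H]1[C@@H]1OC(=O)C(CO[Si](c2ccccc2)(c2ccccc2)C(C)(C)C)=C1[C@H](O)CC(Br)=C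
F4 | step 17 | methacrylate ester of F3 at the (1R) carbinol | CC(C)=CCC[C@]1(C)O[C@@H]1[C@@H]1OC(=O)C(CO[Si](c2ccccc2)(c2ccccc2)C(C)(C)C)=C1[C@H](OC(=O)C(C)=C)CC(Br)=C
F5 | step 17 | F4 with the 4-methylpent-3-enyl chain cut to 3-oxopropyl (C1 aldehyde) | O=CCC[C@]1(C)O[C@@H]1[C@@H]1OC(=O)C(CO[Si](c2ccccc2)(c2ccccc2)C(C)(C)C)=C1[C@H](OC(=O)C(C)=C)CC(Br)=C
F6 | step 17 | (4S,5R,6R,8R)-13-[(tert-butyldiphenylsilyl)oxy]-4,5-epoxy-1-hydroxy-8-(methacryloyloxy)germacra-7(11),10(14)-dien-12,6-olide (both C1 epimers) | C=C(C)C(=O)O[C@@H]1CC(=C)C(O)CC[C@]2(C)O[C@@H]2[C@@H]2OC(=O)C(CO[Si](c3ccccc3)(c3ccccc3)C(C)(C)C)=C21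
F7 | step 17 | (4S,5R,6R,8R)-4,5-epoxy-1,13-dihydroxy-8-(methacryloyloxy)germacra-7(11),10(14)-dien-12,6-olide (both C1 epimers) | C=C(C)C(=O)O[C@@H]1CC(=C)C(O)CC[C@]2(C)O[C@@H]2[C@@H]2OC(=O)C(CO)=C21
F8 | step 17 | (4S,5R,6R,8R)-13-acetoxy-4,5-epoxy-1-hydroxy-8-(methacryloyloxy)germacra-7(11),10(14)-dien-12,6-olide (both C1 epimers) | C=C(C)C(=O)O[C@@H]1CC(=C)C(O)CC[C@]2(C)O[C@@H]2[C@@H]2OC(=O)C(COC(C)=O)=C21
F9 | step 8 | (2S,3S)-3-methyl-3-(4-methylpent-3-en-1-yl)oxirane-2-carboxylic acid | CC(C)=CCC[C@]1(C)O[C@@H]1C(=O)O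
F10 | step 8 | S-phenyl (2S,3S)-3-methyl-3-(4-methylpent-3-en-1-yl)oxirane-2-carbothioate | CC(C)=CCC[C@]1(C)O[C@@H]1C(=O)Sc1ccccc1
F11 | step 8 | methyl (2Z,4R)-2-{[(tert-butyldiphenylsilyl)oxy]methyl}-4,5-bis[(triethylsilyl)oxy]-3-(trimethylstannyl)pent-2-enoate | COC(=O)/C(CO[Si](c1ccccc1)(c1ccccc1)C(C)(C)C)=C(\[Sn](C)(C)C)[C@H](O[Si](CC)(CC)CC)CO[Si](CC)(CC)CC
F12 | step 8 | C6 ketone corresponding to 11: methyl 2-{[(tert-butyldiphenylsilyl)oxy]methyl}-3-[(1S)-1,2-bis(triethylsilyloxy)ethyl]-4-[(2S,3S)-3-methyl-3-(4-methylpent-3-en-1-yl)oxiran-2-yl]-4-oxobut-2-enoate (keto group cis to the ester) | CC(C)=CCC[C@]1(C)O[C@@H]1C(=O)/C(=C(/CO[Si](c1ccccc1)(c1ccccc1)C(C)(C)C)C(=O)OC)[C@H](O[Si](CC)(CC)CC)CO[Si](CC)(CC)CC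
F13 | step 2 | (4R)-N-methoxy-N,2,2-trimethyl-1,3-dioxolane-4-carboxamide | CON(C)C(=O)[C@H]1COC(C)(C)O1
F0 | step 16 | none | none
F14 | step 20 | (4S,5R,6R,8R)-4,5-epoxy-13-hydroxy-8-(methacryloyloxy)-1-oxogermacra-7(11),10(14)-dien-12,6-olide | C=C(C)C(=O)O[C@@H]1CC(=C)C(=O)CC[C@]2(C)O[C@@H]2[C@@H]2OC(=O)C(CO)=C21
A1 | alternative 1 | open-chain (Z)-enol triflate methyl ester with C6 aldehyde, C8 methacrylate, C13 acetate and C1 TBS ether | C=C(C)C(=O)O[C@H](CC(=C)[C@H](O[Si](C)(C)C(C)(C)C)CC[C@]1(C)O[C@@H]1C=O)/C(OS(=O)(=O)C(F)(F)F)=C(\COC(C)=O)C(=O)OC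
A2 | alternative 1 | epoxy butenolide macrocycle with C1 TBS ether, C8 methacrylate and C13 acetate | C=C(C)C(=O)O[C@@H]1CC(=C)[C@H](O[Si](C)(C)C(C)(C)C)CC[C@]2(C)O[C@@H]2[C@@H]2OC(=O)C(COC(C)=O)=C21
A3 | alternative 2 | twelve-membered allyl β-keto lactone (ester oxygen on C3, Z C4=C5, 6-epi TES ether) | COc1ccc(CO[C@@H]2CC(=C)C(=O)CC(=O)OC/C(C)=C\[C@@H](O[Si](CC)(CC)CC)/C2=C(\CO[Si](C)(C)C(C)(C)C)COCc2ccc(OC)cc2)cc1
A4 | alternative 2 | ten-membered α-methylene ketone with Z C4=C5 and 6-epi TES ether | COc1ccc(CO[C@@H]2CC(=C)C(=O)CC/C(C)=C\[C@@H](O[Si](CC)(CC)CC)/C2=C(\CO[Si](C)(C)C(C)(C)C)COCc2ccc(OC)cc2)cc1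
A5 | alternative 3 | butenolide with C10 alkenyl bromide, C4 vinyl group, C4/C5 acetonide and two p-methoxybenzyl ethers | COc1ccc(CO[C@H](CC(Br)=C)C2=C(COCc3ccc(OC)cc3)C(=O)O[C@H]2[C@@H]2OC(C)(C)O[C@@]2(C)C=C)cc1
A6 | alternative 3 | ten-membered enone with C4/C5 acetonide and butenolide | COc1ccc(CO[C@@H]2CC(=C)C(=O)CC[C@]3(C)OC(C)(C)O[C@H]3[C@@H]3OC(=O)C(COCc4ccc(OC)cc4)=C32)cc1
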